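Assumption: 1-chloro-3-methoxypropan-2-one (15), 4-(benzyloxy)-3-methoxybenzyl alcohol (10) and 2-bromoethyl trifluoromethanesulfonate (19) are treated as purchasable, and the target is the all-S isomer, (3S,4S) in both lactones.

## The problem

The target is an unsymmetrical dimer of two trans-3,4-dibenzylbutyrolactones that are joined only through a diaryl ether oxygen between C4 of ring A and C3 of ring B. Each lactone carries a 3,4-dimethoxybenzyl group at C4; the C3 benzyl group of the first lactone is ring A (4-aryloxy-3-methoxyphenyl) and that of the second is ring B (C1 benzylic, C3 aryloxy, C4 hydroxyl, C5 methoxy). The four stereocentres, all S, form two remote pairs: within each lactone C4 can control C3, because an enolate is alkylated anti to the C4 substituent and trans is also the stable arrangement, but neither lactone can control the other. Both halves must therefore come from one enantiopure building block, (S)-4-(3,4-dimethoxybenzyl)butyrolactone. The ether oxygen lies between an ortho methoxy group on ring A and the C4 oxygen on ring B, on two electron-rich rings, an unfavourable setting for copper-mediated or SNAr ether formation. The lactones are open to nucleophiles and strong base and their C3–H is epimerisable, and the free phenol of ring B, para to a benzylic CH2, is sensitive to oxidants, so it should be released last. Ring B has oxygens on three neighbouring carbons (C3, C4, C5), hydrogens at C2 and C6 and its only carbon substituent at C1. That is the substitution pattern of a 3,5-dioxygenated 4H-pyran-4-one in which C1 takes the place of the ring oxygen, and it is what allows ring B to be built from a pyranone.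

## Retrosynthesis

**29 to 28.** The O–Si bond at C4 of ring B is cut. The silyl group is not an added protecting group: it is the activator of the ring-forming step and arrives on the phenol oxygen by itself. The forward step only has to remove it with buffered fluoride without touching the lactones.

**28 to 18 and 23.** The C1–C2 and C1–C6 bonds of ring B are cut, so that C1 with its CH2–lactone arm becomes the ylide carbon of phosphonium salt 23 and the other five ring carbons, with all three oxygens, become pyranone 18. Cutting the diaryl ether C–O bond instead would ask for a hindered coupling between two electron-rich rings, and cutting the benzylic C–C bonds still presupposes that ether. With the chosen cut the pentasubstituted arene disappears, the ether oxygen becomes an ordinary phenol ether that can be made by SN2 chemistry, and both fragments are monomeric lactones derived from 9. The forward step asks that ylide 24 attack an α carbon of the silyloxypyrylium ion 25, that adduct 26 open to 27 and that 27 close by Wittig olefination, all in the presence of two lactones; no stereocentre is at stake.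

**18 to 16, then 14 and 15.** The pyranone is cut at O1–C2, O1–C6, C2–C3 and C5–C6, which returns the 1-aryloxy-3-methoxypropan-2-one 16. The two missing ring carbons enter as the dimethylaminomethylene groups of bis(enaminone) 17 and the ring oxygen on aqueous acid treatment. The aryl O–CH2 bond of 16 is then cut to phenol 14 and chloroketone 15, so the hindered ether oxygen is attached by a Williamson reaction at a primary α-keto carbon. The forward steps must be mild enough for the lactone, whose C3 has only one hydrogen and cannot form an enaminone.

**14 to 13, then 9 and 11.** The C3–CH2(ring A) bond is cut. Alkylation of lithium enolate 12 with benzyl bromide 11 (from alcohol 10) anti to the C4 group sets C3, and the benzyl ether is needed only to carry the phenol through the enolate step.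

**23 to 21 and 22, then 9 and 19.** The P–C bond is cut first. Quaternisation of phosphine 22 by the primary bromide 21 is neutral, leaves the lactone and its C3–H alone and gives a salt that can be crystallised and dried. The C3–CH2 bond of 21 is then cut to the sodium enolate 20 of lactone 9 and the bromoethyl triflate 19: the triflate leaves far faster than the bromide, so the bromoethyl unit is transferred intact and enters anti to C4. Because this branch never passes through a ylide, ylide 24 is made only once, from a weighed amount of pure 23, at the moment the key step needs it.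

**9 to 7, then 4, 5, 1 and 2.** The lactone is opened at O1–C2 and the C3–C4 bond (lactone numbering) is cut. The single C4 stereocentre comes from alkylation of the oxazolidinone imide 4 (from acid 1 and auxiliary 2, via 3) with bromoacetate 5 through enolate 6. Reductive removal of the auxiliary gives 8, and acid closes the lactone. The sense of induction is predictable, and diastereomers can be removed at 7, which matters because two molecules of 9 end up in every molecule of 29.

## Roads not taken

**Alternative 1:** The cut is at both C3–benzylic bonds at once, back to the diaryl ether dialdehyde A1 and two equivalents of enolate 12.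
- Forward key step: a two-directional aldol addition gives the bis(aldol adduct) A2 with C3 anti to C4 and the carbinol centres uncontrolled. Double benzylic hydrogenolysis, which also removes the benzyl ether, would give 29.
- Merits: this is the most convergent plan. It needs one lactone and one ether building block, both reaction types are standard in lignan chemistry, and the carbinol configuration is irrelevant.
- Weak points: the whole difficulty moves into A1, whose hindered ether must be made by copper-mediated coupling or SNAr on a phenol flanked by two oxygens. Both aldol additions must go to completion. The deoxygenation has to work on four carbinol diastereomers, where elimination to benzylidene lactones would endanger C3.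
- Comparison: in step count and in reliance on proven reactions this road is better than the chosen one. Against that, the chosen plan forms the ether by simple O-alkylation, sets C3 by direct alkylation with no oxidation-level detour on the dimer, and builds ring B with full regiocontrol.

**Alternative 2:** The cut is at the O1–C5 bond of the building block only: 3-(3,4-dimethoxybenzyl)cyclobutanone A3 is desymmetrised to the (S)-lactone A4, which is identical with 9.
- Forward key step: a catalytic asymmetric Baeyer–Villiger oxidation, with a chiral Brønsted acid and aqueous peroxide or with a monooxygenase, inserts oxygen into one of the two enantiotopic C(O)–CH2 bonds.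
- Merits: it is catalytic, needs no auxiliary, has no regiochemical issue and is short.
- Weak points: the stereocentre is remote from the carbonyl and bears a flexible benzyl group, so enantiotopic discrimination is uncertain. A4 offers no diastereomer stage for upgrading, and every enantiomeric impurity becomes a diastereomeric impurity in the dimer. The oxidant also meets an electron-rich arene. The road says nothing about joining the halves.
- Comparison: it is more atom-economical than steps 1 to 3 and could replace them. The chosen sequence offers instead a predictable sense of induction and purification at the diastereomer 7.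

**Alternative 3:** The cut is at both aryl–CH2 bonds, back to the diaryl ether bis(pinacol boronate) A5 and two equivalents of the (S)-3-methylene lactone A6.
- Forward key step: twofold conjugate arylation under [Rh(cod)OH]2 in aqueous dioxane, in which protonation of the rhodium enolates creates both C3 centres, gives the benzyl ether A7. Hydrogenolysis would follow.
- Merits: the plan is convergent, the conditions are neutral and lactone-tolerant, and the reaction type is established for α-methylene carbonyl compounds.
- Weak points: C3 is set by a proton transfer. Kinetic protonation anti to the C4 group would place the new arylmethyl group cis, so base equilibration at two centres of the dimer would probably be needed. β-Hydride elimination, and migration of the exocyclic double bond into the ring (which would erase C4), compete. A5 still needs the hindered ether plus two borylations, and electron-rich boronates protodeboronate.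
- Comparison: the length is comparable and the key reaction is better precedented than the chosen one. The chosen plan sets against this a C3 fixed by C–C bond formation anti to C4 in each half before the halves meet, and no aryl ether coupling.

Key step: step 11

## Route

Step 1
Reactants: 1 3-(3,4-dimethoxyphenyl)propanoic acid; 2 (R)-4-benzyloxazolidin-2-one
Product: 4 (R)-4-benzyl-3-[3-(3,4-dimethoxyphenyl)propanoyl]oxazolidin-2-one, via mixed pivalic anhydride 3 (not isolated)
Conditions: PivCl, Et3N, THF, −20 °C; then 2, LiCl, −20 °C to rt
Reagents that add atoms: none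
Why: N-acylation of the oxazolidinone through the mixed anhydride under LiCl/Et3N activation; the unhindered acyl carbon of 3 is attacked in preference to the pivaloyl carbon.

Step 2
Reactants: 4 (R)-4-benzyl-3-[3-(3,4-dimethoxyphenyl)propanoyl]oxazolidin-2-one; 5 tert-butyl bromoacetate
Product: 7 tert-butyl (3S)-4-[(4R)-4-benzyl-2-oxooxazolidin-3-yl]-3-(3,4-dimethoxybenzyl)-4-oxobutanoate, via sodium imide enolate 6 (not isolated)
Conditions: NaN(SiMe3)2, THF, −78 °C; then 5, −78 to −40 °C
Reagents that add atoms: none
Why: Evans oxazolidinone alkylation: the chelated (Z)-enolate 6 is alkylated on the face away from the benzyl group of the (R)-auxiliary, which sets the new centre as S. Minor diastereomer can be removed here by chromatography or crystallisation.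

Step 3
Reactants: 7 tert-butyl (3S)-4-[(4R)-4-benzyl-2-oxooxazolidin-3-yl]-3-(3,4-dimethoxybenzyl)-4-oxobutanoate
Product: 9 (S)-4-(3,4-dimethoxybenzyl)dihydrofuran-2(3H)-one, via hydroxy ester 8 (not isolated)
Conditions: LiBH4, MeOH (1 equiv), THF, 0 °C; then TFA, CH2Cl2, 0 °C to rt
Reagents that add atoms: none
Why: Reductive cleavage of the auxiliary: LiBH4 reduces the imide carbonyl much faster than the tert-butyl ester, and acid then cleaves the tert-butyl ester and closes the γ-lactone. The stereocentre is not α to any carbonyl at either stage and cannot epimerise.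

Step 4
Reactants: 10 4-(benzyloxy)-3-methoxybenzyl alcohol
Product: 11 4-(benzyloxy)-3-methoxybenzyl bromide
Conditions: PBr3, Et2O, 0 °C
Reagents that add atoms: phosphorus tribromide, BrP(Br)Br
Why: Standard conversion of a benzylic alcohol into the bromide; the electron-rich bromide should be used directly without storage.

Step 5
Reactants: 9 (S)-4-(3,4-dimethoxybenzyl)dihydrofuran-2(3H)-one; 11 4-(benzyloxy)-3-methoxybenzyl bromide
Product: 13 (3S,4S)-3-[4-(benzyloxy)-3-methoxybenzyl]-4-(3,4-dimethoxybenzyl)dihydrofuran-2(3H)-one, via lithium enolate 12 (not isolated)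
Conditions: LiN(SiMe3)2, THF, −78 °C; then 11, DMPU, −78 to −20 °C
Reagents that add atoms: none
Why: Lactone enolate alkylation, the standard entry to trans-dibenzylbutyrolactones: the bromide approaches 12 anti to the C4 benzyl group, so C3 is set as S (trans) by 1,2-induction from C4.

Step 6
Reactants: 13 (3S,4S)-3-[4-(benzyloxy)-3-methoxybenzyl]-4-(3,4-dimethoxybenzyl)dihydrofuran-2(3H)-one
Product: 14 (3S,4S)-4-(3,4-dimethoxybenzyl)-3-(4-hydroxy-3-methoxybenzyl)dihydrofuran-2(3H)-one (the enantiomer of natural arctigenin)
Conditions: H2 (1 atm), Pd/C, EtOAc–EtOH, rt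
Reagents that add atoms: none
Why: Hydrogenolysis of the benzyl ether; the lactone C–O bond is not benzylic and nothing else is reducible under these conditions.

Step 7
Reactants: 14 (3S,4S)-4-(3,4-dimethoxybenzyl)-3-(4-hydroxy-3-methoxybenzyl)dihydrofuran-2(3H)-one; 15 1-chloro-3-methoxypropan-2-one
Product: 16 (3S,4S)-4-(3,4-dimethoxybenzyl)-3-[3-methoxy-4-(3-methoxy-2-oxopropoxy)benzyl]dihydrofuran-2(3H)-one
Conditions: K2CO3, KI (cat.), acetone, 50 °C
Reagents that add atoms: none
Why: Williamson etherification of a phenoxide with a highly SN2-reactive α-chloroketone; K2CO3 deprotonates only the phenol, so the lactone and its C3–H are not touched.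

Step 8
Reactants: 16 (3S,4S)-4-(3,4-dimethoxybenzyl)-3-[3-methoxy-4-(3-methoxy-2-oxopropoxy)benzyl]dihydrofuran-2(3H)-one
Product: 18 3-(4-{[(3S,4S)-4-(3,4-dimethoxybenzyl)-2-oxotetrahydrofuran-3-yl]methyl}-2-methoxyphenoxy)-5-methoxy-4H-pyran-4-one, via bis(enaminone) 17 (not isolated)
Conditions: Me2NCH(OMe)2 (excess), toluene, 110 °C; concentrate; then 1 M HCl, THF, 50 °C
Reagents that add atoms: N,N-dimethylformamide dimethyl acetal, COC(OC)N(C)C; water, O
Why: Amide acetal condensation at both activated α-methylene groups of the ketone gives 17; acid hydrolysis of one enaminone to the enol and addition–elimination at the other, with loss of dimethylamine, closes the 4-pyranone. The lactone C3 carries a single hydrogen and cannot form an enaminone.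

Step 9
Reactants: 9 (S)-4-(3,4-dimethoxybenzyl)dihydrofuran-2(3H)-one; 19 2-bromoethyl trifluoromethanesulfonate
Product: 21 (3S,4S)-3-(2-bromoethyl)-4-(3,4-dimethoxybenzyl)dihydrofuran-2(3H)-one, via sodium lactone enolate 20 (not isolated)
Conditions: NaN(SiMe3)2 (1.0 equiv), THF, −78 °C; then 19 (1.3 equiv), −78 °C; AcOH quench at −78 °C
Reagents that add atoms: none
Why: Lactone enolate alkylation with a primary alkyl triflate: the triflate is displaced far faster than the bromide, so the bromoethyl group is transferred intact, and attack anti to the C4 benzyl group gives the trans (3S,4S) lactone. The reactive sodium enolate consumes the triflate at −78 °C without a polar co-solvent, which leaves little time for proton transfer to the product and the cyclopropane closure that would follow.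

Step 10
Reactants: 21 (3S,4S)-3-(2-bromoethyl)-4-(3,4-dimethoxybenzyl)dihydrofuran-2(3H)-one; 22 triphenylphosphine
Product: 23 {2-[(3S,4S)-4-(3,4-dimethoxybenzyl)-2-oxotetrahydrofuran-3-yl]ethyl}triphenylphosphonium bromide
Conditions: 22 (1.2 equiv), MeCN, 80 °C; then Et2O (precipitation)
Reagents that add atoms: none
Why: SN2 quaternisation of triphenylphosphine by a primary alkyl bromide; the medium is neutral, so the lactone and its C3–H are untouched, and the salt can be crystallised and dried before the key step.

Step 11
Reactants: 18 3-(4-{[(3S,4S)-4-(3,4-dimethoxybenzyl)-2-oxotetrahydrofuran-3-yl]methyl}-2-methoxyphenoxy)-5-methoxy-4H-pyran-4-one; 23 {2-[(3S,4S)-4-(3,4-dimethoxybenzyl)-2-oxotetrahydrofuran-3-yl]ethyl}triphenylphosphonium bromide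
Product: 28 tert-butyldimethylsilyl ether of the target at the C4 oxygen of ring B, via phosphorus ylide 24 (not isolated), via silyloxypyrylium triflate 25 (not isolated), via pyranylphosphonium triflate 26 (not isolated), via dienal ylide 27 (not isolated)
Conditions: 18, TBSOTf (1.0 equiv), CH2Cl2, 0 °C to rt, then −78 °C; add 24 [from 23, NaN(SiMe3)2 (1.0 equiv), THF, −78 to 0 °C]; then NaN(SiMe3)2 (1.05 equiv), −78 to 40 °C
Reagents that add atoms: tert-butyldimethylsilyl trifluoromethanesulfonate, CC(C)(C)[Si](C)(C)OS(=O)(=O)C(F)(F)F
Why: Proposed new method: silylation of the pyranone carbonyl of 18 gives the 4-silyloxypyrylium ion 25, whose α carbons (C2 and C6) are its most electrophilic sites; ylide 24 adds there to give the 2H-pyran 26, and deprotonation next to phosphorus triggers cleavage of the ring O–C bond (a 6π electrocyclic opening, equivalently β-elimination of the ring oxygen) to the push–pull dienal ylide 27, whose ylide carbon olefinates the aldehyde, expels Ph3PO and leaves the benzene ring. The closest known reaction types are the conversion of 2,4,6-trisubstituted pyrylium salts into benzenes with alkylidenephosphoranes or nitromethane and the addition of carbon nucleophiles to C2 of 4-silyloxypyrylium ions made from 4-pyranones; new here is their combination on an α-unsubstituted 3,5-dioxygenated pyranone with a non-stabilised ylide. Ring B closes by a 6-exo-trig intramolecular Wittig olefination (ylide carbon onto the formyl carbon, C=O outside the forming ring), which makes the C1–C6 bond after the intermolecular addition has made C1–C2. No stereocentre is created: the two sp3 centres of 26 are erased on aromatisation and the four lactone centres are remote from the reacting atoms. The step needs site selectivity for the pyrylium α carbons over C4 and over the lactone carbonyls; C4 is shielded and deactivated by its silyloxy group, a cation outcompetes neutral esters at −78 °C, and attack at either α carbon converges on the same arene. It also needs the ylide carbon and the aldehyde on the same side of the chain: the double bond of 27 next to the formyl group is cis because it comes from the ring, and the one next to phosphorus can turn because the phosphonium dienolate resonance form lowers its bond order and because 27 can reclose to the 2H-pyran. Adding 24 to 25, not the reverse, keeps the ylide from deprotonating 26, and exactly one equivalent of the silyl triflate leaves none to quench the ylide.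

Step 12
Reactants: 28 tert-butyldimethylsilyl ether of the target at the C4 oxygen of ring B
Product: 29 (3S,4S)-3-[4-(5-{[(3S,4S)-4-(3,4-dimethoxybenzyl)-2-oxotetrahydrofuran-3-yl]methyl}-2-hydroxy-3-methoxyphenoxy)-3-methoxybenzyl]-4-(3,4-dimethoxybenzyl)dihydrofuran-2(3H)-one (target)
Conditions: Bu4NF, AcOH, THF, 0 °C
Reagents that add atoms: none
Why: Fluoride cleavage of an aryl silyl ether; acetic acid buffers the phenoxide so that the lactones are neither opened nor epimerised.

## Compound list

1 | 3-(3,4-dimethoxyphenyl)propanoic acid | COc1ccc(CCC(=O)O)cc1OC | starting material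
2 | (R)-4-benzyloxazolidin-2-one | O=C1N[C@H](Cc2ccccc2)CO1 | starting material
3 | 3-(3,4-dimethoxyphenyl)propanoic pivalic anhydride | COc1ccc(CCC(=O)OC(=O)C(C)(C)C)cc1OC | intermediate (not isolated)
4 | (R)-4-benzyl-3-[3-(3,4-dimethoxyphenyl)propanoyl]oxazolidin-2-one | COc1ccc(CCC(=O)N2[C@H](Cc3ccccc3)COC2=O)cc1OC | intermediate
5 | tert-butyl bromoacetate | CC(C)(C)OC(=O)CBr | starting material
6 | sodium (Z)-enolate of 4 | COc1ccc(C/C=C(\[O-])N2[C@H](Cc3ccccc3)COC2=O)cc1OC.[Na+] | intermediate (not isolated)
7 | tert-butyl (3S)-4-[(4R)-4-benzyl-2-oxooxazolidin-3-yl]-3-(3,4-dimethoxybenzyl)-4-oxobutanoate | COc1ccc(C[C@@H](CC(=O)OC(C)(C)C)C(=O)N2[C@H](Cc3ccccc3)COC2=O)cc1OC | intermediate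
8 | tert-butyl (3S)-4-(3,4-dimethoxyphenyl)-3-(hydroxymethyl)butanoate | COc1ccc(C[C@@H](CC(=O)OC(C)(C)C)CO)cc1OC | intermediate (not isolated)
9 | (S)-4-(3,4-dimethoxybenzyl)dihydrofuran-2(3H)-one | COc1ccc(C[C@@H]2COC(=O)C2)cc1OC | intermediate
10 | 4-(benzyloxy)-3-methoxybenzyl alcohol | COc1cc(CO)ccc1OCc1ccccc1 | starting material
11 | 4-(benzyloxy)-3-methoxybenzyl bromide | COc1cc(CBr)ccc1OCc1ccccc1 | intermediate
12 | lithium enolate of 9 | COc1ccc(C[C@@H]2COC([O-])=C2)cc1OC.[Li+] | intermediate (not isolated)
13 | (3S,4S)-3-[4-(benzyloxy)-3-methoxybenzyl]-4-(3,4-dimethoxybenzyl)dihydrofuran-2(3H)-one | COc1ccc(C[C@@H]2COC(=O)[C@H]2Cc2ccc(OCc3ccccc3)c(OC)c2)cc1OC | intermediate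
14 | (3S,4S)-4-(3,4-dimethoxybenzyl)-3-(4-hydroxy-3-methoxybenzyl)dihydrofuran-2(3H)-one | COc1ccc(C[C@@H]2COC(=O)[C@H]2Cc2ccc(O)c(OC)c2)cc1OC | intermediate
15 | 1-chloro-3-methoxypropan-2-one | COCC(=O)CCl | starting material
16 | (3S,4S)-4-(3,4-dimethoxybenzyl)-3-[3-methoxy-4-(3-methoxy-2-oxopropoxy)benzyl]dihydrofuran-2(3H)-one | COc1ccc(C[C@@H]2COC(=O)[C@H]2Cc2ccc(OCC(=O)COC)c(OC)c2)cc1OC | intermediate
17 | (3S,4S)-3-(4-{[1,5-bis(dimethylamino)-4-methoxy-3-oxopenta-1,4-dien-2-yl]oxy}-3-methoxybenzyl)-4-(3,4-dimethoxybenzyl)dihydrofuran-2(3H)-one (alkene geometry not defined) | COc1ccc(C[C@@H]2COC(=O)[C@H]2Cc2ccc(OC(=CN(C)C)C(=O)C(OC)=CN(C)C)c(OC)c2)cc1OC | intermediate (not isolated)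
18 | 3-(4-{[(3S,4S)-4-(3,4-dimethoxybenzyl)-2-oxotetrahydrofuran-3-yl]methyl}-2-methoxyphenoxy)-5-methoxy-4H-pyran-4-one | COc1ccc(C[C@@H]2COC(=O)[C@H]2Cc2ccc(Oc3cocc(OC)c3=O)c(OC)c2)cc1OC | intermediate
19 | 2-bromoethyl trifluoromethanesulfonate | O=S(=O)(OCCBr)C(F)(F)F | starting material
20 | sodium enolate of 9 | COc1ccc(C[C@@H]2COC([O-])=C2)cc1OC.[Na+] | intermediate (not isolated)
21 | (3S,4S)-3-(2-bromoethyl)-4-(3,4-dimethoxybenzyl)dihydrofuran-2(3H)-one | COc1ccc(C[C@@H]2COC(=O)[C@H]2CCBr)cc1OC | intermediate
22 | triphenylphosphine | c1ccc(P(c2ccccc2)c2ccccc2)cc1 | starting material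
23 | {2-[(3S,4S)-4-(3,4-dimethoxybenzyl)-2-oxotetrahydrofuran-3-yl]ethyl}triphenylphosphonium bromide | COc1ccc(C[C@@H]2COC(=O)[C@H]2CC[P+](c2ccccc2)(c2ccccc2)c2ccccc2)cc1OC.[Br-] | intermediate
24 | {2-[(3S,4S)-4-(3,4-dimethoxybenzyl)-2-oxotetrahydrofuran-3-yl]ethylidene}triphenylphosphorane | COc1ccc(C[C@@H]2COC(=O)[C@H]2CC=P(c2ccccc2)(c2ccccc2)c2ccccc2)cc1OC | intermediate (not isolated)
25 | 4-(tert-butyldimethylsilyloxy)pyrylium triflate of 18 (3-aryloxy, 5-methoxy) | COc1ccc(C[C@@H]2COC(=O)[C@H]2Cc2ccc(Oc3c[o+]cc(OC)c3O[Si](C)(C)C(C)(C)C)c(OC)c2)cc1OC.[O-]S(=O)(=O)C(F)(F)F | intermediate (not isolated)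
26 | 2H-pyran-2-yl phosphonium triflate from addition of 24 to 25, drawn as the adduct at the α carbon next to C–OMe; the two new sp3 centres are undefined and the regioisomer converges | COc1ccc(C[C@@H]2COC(=O)[C@H]2CC(C2OC=C(Oc3ccc(C[C@@H]4C(=O)OC[C@H]4Cc4ccc(OC)c(OC)c4)cc3OC)C(O[Si](C)(C)C(C)(C)C)=C2OC)[P+](c2ccccc2)(c2ccccc2)c2ccccc2)cc1OC.[O-]S(=O)(=O)C(F)(F)F | intermediate (not isolated)
27 | ring-opened dienal ylide: 2-aryloxy-4-methoxy-3-silyloxy-6-(triphenylphosphoranylidene)hexa-2,4-dienal carrying the lactonylmethyl group at C6; 2,3-double bond cis (formyl group and C4 on the same side), 4,5-double bond not fixed | COc1ccc(C[C@@H]2COC(=O)[C@H]2CC(C=C(OC)\C(O[Si](C)(C)C(C)(C)C)=C(/C=O)Oc2ccc(C[C@@H]3C(=O)OC[C@H]3Cc3ccc(OC)c(OC)c3)cc2OC)=P(c2ccccc2)(c2ccccc2)c2ccccc2)cc1OC | intermediate (not isolated)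
28 | tert-butyldimethylsilyl ether of the target (silyl on the C4 oxygen of ring B) | COc1ccc(C[C@@H]2COC(=O)[C@H]2Cc2ccc(Oc3cc(C[C@@H]4C(=O)OC[C@H]4Cc4ccc(OC)c(OC)c4)cc(OC)c3O[Si](C)(C)C(C)(C)C)c(OC)c2)cc1OC | intermediate
29 | (3S,4S)-3-[4-(5-{[(3S,4S)-4-(3,4-dimethoxybenzyl)-2-oxotetrahydrofuran-3-yl]methyl}-2-hydroxy-3-methoxyphenoxy)-3-methoxybenzyl]-4-(3,4-dimethoxybenzyl)dihydrofuran-2(3H)-one | COc1ccc(C[C@@H]2COC(=O)[C@H]2Cc2ccc(Oc3cc(C[C@@H]4C(=O)OC[C@H]4Cc4ccc(OC)c(OC)c4)cc(OC)c3O)c(OC)c2)cc1OC | target

## Step count and risks

Total step count: 12. Longest linear sequence: 9 steps (steps 1, 2, 3, 5, 6, 7, 8, 11, 12 from acid 1); the phosphonium branch (steps 9 and 10) starts from 9, and step 4 is a side branch.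

**Step 11 (key step).**
- Most likely failure: the ylide is consumed without C–C bond formation, by attack at silicon (desilylation back to 18) or by electron transfer to the pyrylium ion. Alternatively, after ring opening the delocalised ylide may be too stabilised to olefinate at temperatures the lactones tolerate, so that the open-chain material is hydrolysed on work-up. Enolisation of the lactones by excess base is a lesser concern.
- Fallback with known chemistry, setting out from 9 and 14 and returning at 29: purchased 4-hydroxy-3-iodo-5-methoxybenzaldehyde F1 would be O-benzylated (BnBr, K2CO3) to 4-(benzyloxy)-3-iodo-5-methoxybenzaldehyde F2, reduced (NaBH4) to [4-(benzyloxy)-3-iodo-5-methoxyphenyl]methanol F3 and brominated (PBr3) to 2-(benzyloxy)-5-(bromomethyl)-1-iodo-3-methoxybenzene F4. Enolate 12 from 9 would be alkylated with F4 as in step 5 to give (3S,4S)-3-[4-(benzyloxy)-3-iodo-5-methoxybenzyl]-4-(3,4-dimethoxybenzyl)dihydrofuran-2(3H)-one F5. Ullmann diaryl ether coupling of F5 with phenol 14 (CuI, picolinic acid, K3PO4, DMSO, 90 °C) would give the benzyl ether of the target F6, and hydrogenolysis (H2, Pd/C) would deliver 29. This accepts the hindered ether coupling that the main route avoids.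

**Step 9.**
- Most likely failure: proton transfer from the product to unreacted enolate, after which the new enolate closes onto the bromide to a spiro-cyclopropane; in addition, elimination of the triflate reagent when the enolate acts as a base, and some O-alkylation by the hard triflate.
- Fallback, setting out from 9 and returning at 21, which separates C–C bond formation from the introduction of the leaving group: 9 would be deprotonated with LiN(SiMe3)2 as in step 5 and enolate 12 alkylated with purchased tert-butyl(2-iodoethoxy)dimethylsilane F7 (THF, DMPU, −78 to −20 °C) to the trans lactone (3S,4S)-3-[2-(tert-butyldimethylsilyloxy)ethyl]-4-(3,4-dimethoxybenzyl)dihydrofuran-2(3H)-one F8, which carries no leaving group and cannot cyclise. Ph3PBr2 in CH2Cl2 would then convert the silyl ether directly into 21, without passing through the free alcohol, which could translactonise.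

**Step 8.**
- Most likely failure: stalling after the first aminomethylenation, and opening of the lactone by methanol or dimethylamine under the hot, mildly basic conditions needed to force the second one; hydrolysis without ring closure in the acid stage is a lesser risk.
- Fallback, setting out from 15 and 9 and returning at 18, which builds the pyranone before the lactone is present so that forcing conditions are harmless: purchased 4-(hydroxymethyl)-2-methoxyphenol F9 would be alkylated at the phenol with 15 (K2CO3, acetone) to 1-[4-(hydroxymethyl)-2-methoxyphenoxy]-3-methoxypropan-2-one F10. Condensation with tert-butoxybis(dimethylamino)methane at 120 °C would give 1,5-bis(dimethylamino)-2-[4-(hydroxymethyl)-2-methoxyphenoxy]-4-methoxypenta-1,4-dien-3-one F11, which aqueous HCl would close to 3-[4-(hydroxymethyl)-2-methoxyphenoxy]-5-methoxy-4H-pyran-4-one F12. Appel bromination (CBr4, PPh3) would give 3-[4-(bromomethyl)-2-methoxyphenoxy]-5-methoxy-4H-pyran-4-one F13, and alkylation of enolate 12 with F13 at −78 °C, anti to C4, would give 18. An unactivated 4-pyranone is a poor acceptor for an ester enolate at that temperature, so benzylation should outrun conjugate addition.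

## Further compounds

F1 | step 11 | 4-hydroxy-3-iodo-5-methoxybenzaldehyde (purchased) | COc1cc(C=O)cc(I)c1O
F2 | step 11 | 4-(benzyloxy)-3-iodo-5-methoxybenzaldehyde | COc1cc(C=O)cc(I)c1OCc1ccccc1
F3 | step 11 | [4-(benzyloxy)-3-iodo-5-methoxyphenyl]methanol | COc1cc(CO)cc(I)c1OCc1ccccc1
F4 | step 11 | 2-(benzyloxy)-5-(bromomethyl)-1-iodo-3-methoxybenzene | COc1cc(CBr)cc(I)c1OCc1ccccc1
F5 | step 11 | (3S,4S)-3-[4-(benzyloxy)-3-iodo-5-methoxybenzyl]-4-(3,4-dimethoxybenzyl)dihydrofuran-2(3H)-one | COc1ccc(C[C@@H]2COC(=O)[C@H]2Cc2cc(I)c(OCc3ccccc3)c(OC)c2)cc1OC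
F6 | step 11 | benzyl ether of the target at the C4 oxygen of ring B | COc1ccc(C[C@@H]2COC(=O)[C@H]2Cc2ccc(Oc3cc(C[C@@H]4C(=O)OC[C@H]4Cc4ccc(OC)c(OC)c4)cc(OC)c3OCc3ccccc3)c(OC)c2)cc1OC
F7 | step 9 | tert-butyl(2-iodoethoxy)dimethylsilane (purchased) | CC(C)(C)[Si](C)(C)OCCI
F8 | step 9 | (3S,4S)-3-[2-(tert-butyldimethylsilyloxy)ethyl]-4-(3,4-dimethoxybenzyl)dihydrofuran-2(3H)-one | COc1ccc(C[C@@H]2COC(=O)[C@H]2CCO[Si](C)(C)C(C)(C)C)cc1OC
F9 | step 8 | 4-(hydroxymethyl)-2-methoxyphenol (purchased) | COc1cc(CO)ccc1O
F10 | step 8 | 1-[4-(hydroxymethyl)-2-methoxyphenoxy]-3-methoxypropan-2-one | COCC(=O)COc1ccc(CO)cc1OC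
F11 | step 8 | 1,5-bis(dimethylamino)-2-[4-(hydroxymethyl)-2-methoxyphenoxy]-4-methoxypenta-1,4-dien-3-one | COC(=CN(C)C)C(=O)C(=CN(C)C)Oc1ccc(CO)cc1OC
F12 | step 8 | 3-[4-(hydroxymethyl)-2-methoxyphenoxy]-5-methoxy-4H-pyran-4-one | COc1cc(CO)ccc1Oc1cocc(OC)c1=O
F13 | step 8 | 3-[4-(bromomethyl)-2-methoxyphenoxy]-5-methoxy-4H-pyran-4-one | COc1cc(CBr)ccc1Oc1cocc(OC)c1=O
A1 | alternative 1 | 4-(benzyloxy)-3-(4-formyl-2-methoxyphenoxy)-5-methoxybenzaldehyde | COc1cc(C=O)ccc1Oc1cc(C=O)cc(OC)c1OCc1ccccc1
A2 | alternative 1 | bis(aldol adduct), carbinol centres undefined | COc1ccc(C[C@@H]2COC(=O)[C@H]2C(O)c2ccc(Oc3cc(C(O)[C@@H]4C(=O)OC[C@H]4Cc4ccc(OC)c(OC)c4)cc(OC)c3OCc3ccccc3)c(OC)c2)cc1OC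
A3 | alternative 2 | 3-(3,4-dimethoxybenzyl)cyclobutan-1-one | COc1ccc(CC2CC(=O)C2)cc1OC
A4 | alternative 2 | (S)-4-(3,4-dimethoxybenzyl)dihydrofuran-2(3H)-one (identical with 9) | COc1ccc(C[C@@H]2COC(=O)C2)cc1OC
A5 | alternative 3 | diaryl ether bis(pinacol boronate): 2-[4-(benzyloxy)-3-methoxy-5-(2-methoxy-4-(pinacolboryl)phenoxy)phenyl]-4,4,5,5-tetramethyl-1,3,2-dioxaborolane | COc1cc(B2OC(C)(C)C(C)(C)O2)ccc1Oc1cc(B2OC(C)(C)C(C)(C)O2)cc(OC)c1OCc1ccccc1
A6 | alternative 3 | (S)-4-(3,4-dimethoxybenzyl)-3-methylenedihydrofuran-2(3H)-one | COc1ccc(C[C@@H]2COC(=O)C2=C)cc1OC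
A7 | alternative 3 | benzyl ether of the target at the C4 oxygen of ring B | COc1ccc(C[C@@H]2COC(=O)[C@H]2Cc2ccc(Oc3cc(C[C@@H]4C(=O)OC[C@H]4Cc4ccc(OC)c(OC)c4)cc(OC)c3OCc3ccccc3)c(OC)c2)cc1OC
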